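**Assumption:** the 1,3-diketones are drawn and named as diketo tautomers although they will exist largely as chelated enols; no step depends on this.

## The problem

The target, 1-[4-hydroxy-2-methoxy-3-(3-methylbut-2-enyl)phenyl]-3-(4-hydroxyphenyl)propane-1,3-dione 12, is an open-chain dibenzoylmethane with no ring to close and no stereocentre, so the task is one of regiochemistry and chemoselectivity. Ring A is substituted on four adjacent carbons: the acyl group at C1', a methyl ether at C2', the prenyl group at C3' and a free hydroxyl at C4'. The prenyl group sits at the most hindered site, between two oxygens, where direct C-prenylation of a resorcinol ketone would give mixtures of C3', C5' and O-alkylation. Three oxygens must be told apart: the C2' methyl ether, the free C4' hydroxyl and the free hydroxyl of ring B. The enolised diketone is cleaved by hot hydroxide or alkoxide, is alkylated at carbon by electrophiles and binds metals, and the prenyl olefin next to a free phenol cyclises to a 2,2-dimethylchroman under strong acid and is reduced over active hydrogenation catalysts. The enabling feature is that the C4' oxygen is the direct neighbour of C3': in a 1,1-dimethylallyl ether on O4' the atoms C3', C4', O4' and the three allyl carbons form the six-atom array of a [3,3] shift. O4' has a second ortho neighbour, C5', and with the C2' oxygen methylated there is no chelate to the carbonyl to fix the C3'–C4' double bond, so the general preference of meta-alkoxy aryl allyl ethers to migrate para to the alkoxy group points to C5'. A sound plan must therefore close C5' while the shift takes place.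

## Retrosynthesis

**12 from 11.** The last cut is the O–CH2 bond of a methoxymethyl ether on ring B, which leads back to 11. The ring B phenol must be masked while the diketone is assembled by enolate chemistry. A benzyl ether would need hydrogenolysis, which the prenyl group forbids. A silyl ether is at risk from the methoxide set free in the condensation. The methoxymethyl ether survives base and heat and falls to dilute acid, which the prenyl phenol tolerates near room temperature.

**11 from 10.** The C5'–H bond is traced back to a C5'–Br bond in 10. The bromine is a temporary blocking group that forces the sigmatropic shift to C3'. The other way to secure C3', a free chelated C2' hydroxyl, would require a later selective methylation of the hindered, hydrogen-bonded C2' hydroxyl in the presence of the C4' hydroxyl and the diketone, which is not defensible. The bromine costs two steps but makes the site of the shift a matter of constitution. The forward step must remove an aryl bromide without touching the trisubstituted olefin.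

**10 from 8, the key disconnection.** The C3'–CH2 bond of the prenyl group is cut and the allyl unit is returned, inverted, to O4'. This gives the 1,1-dimethylallyl ether 8, with the cyclohexadienone 9 as the transient link. Against direct C-prenylation of a phenol this cut puts the five-carbon unit in by an intramolecular, concerted path that can only reach an ortho carbon. Only C3' is open, since C5' carries bromine and the para position C1' carries the acyl group. The precursor 8 has no free ring A phenol, so the tertiary ether also serves as the C4' protecting group during diketone formation. This is the case for making the shift late and not at the acetophenone stage. The forward reaction must proceed at a temperature the enolised diketone tolerates.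

**8 from 5 and 7.** The bond between the central CH2 and the ring B carbonyl is cut, giving the methyl ketone 5 and the non-enolisable ester 7. The reverse polarity, a ring A ester with a ring B methyl ketone, would serve equally in principle. The ring A acetophenone 1 is the commercially available piece, so the ketone is placed on ring A. A crossed Claisen condensation builds the whole diketone in one step from two simple halves.

**7 from 6.** The methoxymethyl ether of 7 is cut to methyl 4-hydroxybenzoate 6.

**5 from 4, and 4 from 2 and 3.** The vinyl group of 5 is traced to the ethynyl group of 4. The O4'–C bond of 4 is cut to the phenol 2 and 3-chloro-3-methylbut-1-yne 3. A tertiary allyl halide would not give the tertiary ether by direct substitution. The copper-mediated propargylic substitution does, and semihydrogenation then reveals the 1,1-dimethylallyl ether.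

**2 from 1.** The C5'–Br bond of 2 is cut to 1-(4-hydroxy-2-methoxyphenyl)ethanone 1. C5' is ortho to the hydroxyl, para to the methoxy group and unhindered, so electrophilic bromination should select it over C3'.

## Roads not taken

**Alternative 1:** Ring A would be built and not bought. The C1'–C2' and C5'–C6' bonds are cut to the ketene-acetal diene 1,1-dimethoxy-2-(3-methylbut-2-enyl)-3-(trimethylsilyloxy)buta-1,3-diene A2 and methyl propiolate A3. Diels–Alder addition of A2 to A3, loss of methanol and desilylation would give methyl 4-hydroxy-2-methoxy-3-(3-methylbut-2-enyl)benzoate A1.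
- Merits: the polarisation of A2 matches that of A3, so the ester should end up next to the methoxy carbon. The prenyl group is in place from the start, with no C3'/C5' question and no blocking group. In this respect the road is better than the chosen plan, which spends two steps on putting bromine on and taking it off.
- Weak points: A2 is a fully substituted, hydrolytically fragile diene that needs several steps of its own, and its C2 substituent hinders the cycloaddition with A3. A1 is still far from the target. Its phenol must be protected and its ester condensed with a ring B methyl ketone enolate, so the total count is higher.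
- Comparison: the chosen plan answers the regiochemical certainty of A1 with a commercial ring A and robust, classical steps.

**Alternative 2:** The bond between ring B and its carbonyl carbon is cut. The beta-keto thioester S-ethyl 3-[2-methoxy-4-(methoxymethoxy)-3-(3-methylbut-2-enyl)phenyl]-3-oxopropanethioate A5 would couple with 4-hydroxyphenylboronic acid A6 under Pd2(dba)3, tri(2-furyl)phosphine and stoichiometric copper thiophene-2-carboxylate, a monovalent copper salt (Liebeskind–Srogl coupling). The product would be the diketone A4, 3-(4-hydroxyphenyl)-1-[2-methoxy-4-(methoxymethoxy)-3-(3-methylbut-2-enyl)phenyl]propane-1,3-dione.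
- Merits: the coupling is neutral and base-free, and A6 needs no protecting group, so A4 stands one acetal cleavage from the target. Here the road is better than the chosen plan, which must protect ring B and use a hydride base.
- Weak points: A5 has an acidic CH2 between two carbonyls, chelates copper and can lose thiol to an acyl ketene on warming. The method is thinly supported on such substrates. The cut also leaves the real difficulty, the prenyl group at C3' of A5, unsolved, so a Claisen shift or an equivalent is needed anyway before A4 can be reached.
- Comparison: the chosen plan builds the diketone skeleton of A4 in one classical condensation from cheaper pieces and keeps its single risk in the sigmatropic step.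

**Alternative 3:** The diketone is masked as the ynone A8, 1-[2-methoxy-4-(methoxymethoxy)-3-(3-methylbut-2-enyl)phenyl]-3-[4-(methoxymethoxy)phenyl]prop-2-yn-1-one. Conjugate addition of pyrrolidine A9 to the beta carbon of A8 and aqueous hydrolysis of the adduct in the same flask would give the doubly protected diketone A7, 1-[2-methoxy-4-(methoxymethoxy)-3-(3-methylbut-2-enyl)phenyl]-3-[4-(methoxymethoxy)phenyl]propane-1,3-dione.
- Merits: the hydration with A9 is mild and the position of the new carbonyl is fixed by the ynone. The masked diketone A8 neither enolises nor chelates, which would be an advantage in any metal-mediated step before the unmasking. A7 loses both acetals in one acid step.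
- Weak points: A8 needs a prenylated ring A acyl donor and a ring B alkyne, so ynone formation and unmasking take the place of a single condensation. The placement of the prenyl group is again left open, and it must be solved before A7 exists.
- Comparison: the chosen plan accepts a free diketone in the palladium-mediated debromination, which the route through A8 and A7 would spare, in exchange for a shorter and more convergent sequence.

Key step: step 6

## Route

Step 1
Reactants: 1 1-(4-hydroxy-2-methoxyphenyl)ethanone
Product: 2 1-(5-bromo-4-hydroxy-2-methoxyphenyl)ethanone
Conditions: NBS, MeCN, 0 °C to rt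
Reagents that add atoms: N-bromosuccinimide, O=C1CCC(=O)N1Br
Why: Electrophilic aromatic bromination of a phenol; C5 is ortho to the hydroxyl, para to the methoxy group and unhindered, whereas C3 lies between both oxygens, so monobromination should go to C5, and the acid-free conditions should spare the ketone alpha position.

Step 2
Reactants: 2 1-(5-bromo-4-hydroxy-2-methoxyphenyl)ethanone; 3 3-chloro-3-methylbut-1-yne
Product: 4 1-[5-bromo-2-methoxy-4-(2-methylbut-3-yn-2-yloxy)phenyl]ethanone
Conditions: CuCl2·2H2O (cat.), DBU, MeCN, 0 °C
Reagents that add atoms: none
Why: Copper-catalysed propargylic etherification of a phenol with a tertiary propargyl chloride, the standard entry to aryl 1,1-dimethylpropargyl ethers; it works best with acidic, electron-poor phenols such as 2, and the ketone and aryl bromide are inert.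

Step 3
Reactants: 4 1-[5-bromo-2-methoxy-4-(2-methylbut-3-yn-2-yloxy)phenyl]ethanone
Product: 5 1-[5-bromo-2-methoxy-4-(2-methylbut-3-en-2-yloxy)phenyl]ethanone
Conditions: H2 (1 atm), Pd/CaCO3 poisoned with Pb(OAc)2 (Lindlar catalyst), quinoline, EtOAc, rt
Reagents that add atoms: none
Why: Lindlar semihydrogenation of the terminal alkyne; the poisoned catalyst with quinoline at one atmosphere should stop at the vinyl group and leave the aryl bromide and ketone intact if hydrogen uptake is followed.

Step 4
Reactants: 6 methyl 4-hydroxybenzoate
Product: 7 methyl 4-(methoxymethoxy)benzoate
Conditions: MOMCl, iPr2NEt, CH2Cl2, 0 °C to rt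
Reagents that add atoms: chloromethyl methyl ether, COCCl
Why: Standard methoxymethyl protection of a phenol; the acetal withstands hydride base and heat and is later removed by dilute acid.

Step 5
Reactants: 5 1-[5-bromo-2-methoxy-4-(2-methylbut-3-en-2-yloxy)phenyl]ethanone; 7 methyl 4-(methoxymethoxy)benzoate
Product: 8 1-[5-bromo-2-methoxy-4-(2-methylbut-3-en-2-yloxy)phenyl]-3-[4-(methoxymethoxy)phenyl]propane-1,3-dione
Conditions: NaH, THF, 0 °C to 60 °C; then aq. NH4Cl, 0 °C
Reagents that add atoms: none
Why: Crossed Claisen condensation of a methyl ketone enolate with a non-enolisable aryl ester, driven by irreversible deprotonation of the diketone formed; the tertiary allyl ether, aryl bromide and acetal are stable to NaH, and the temperature stays below that needed for the sigmatropic shift.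

Step 6
Reactants: 8 1-[5-bromo-2-methoxy-4-(2-methylbut-3-en-2-yloxy)phenyl]-3-[4-(methoxymethoxy)phenyl]propane-1,3-dione
Product: 10 1-[5-bromo-4-hydroxy-2-methoxy-3-(3-methylbut-2-enyl)phenyl]-3-[4-(methoxymethoxy)phenyl]propane-1,3-dione, via ortho-dienone 9 (not isolated)
Conditions: PhNEt2, 140 °C, argon
Reagents that add atoms: none
Why: Aromatic Claisen rearrangement of an aryl 1,1-dimethylallyl ether to an ortho-prenylphenol, the closest known reaction type. In a concerted, suprafacial [3,3] shift through a chair-like transition state the terminal CH2 of the allyl unit bonds to C3' as the O4'–C bond breaks, giving cyclohexadienone 9, which enolises to the phenol 10. The allyl unit is inverted, so the tertiary ether emerges as the linear prenyl group. No ring is closed, and the sp3 centre at C3' of 9 is lost on aromatisation, so no stereocentre results. The selectivity needed is C3' over C5': C5' carries bromine, so a shift there would give a dienone that cannot enolise and should revert, and the para position C1' is occupied by the acyl group, leaving C3' as the only productive terminus. The geminal methyl groups weaken the O–C bond and lower the temperature needed, which the enolised diketone and the acetal should tolerate. The amine solvent buffers traces of acid that would ionise the tertiary ether or cyclise the product to a chroman.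

Step 7
Reactants: 10 1-[5-bromo-4-hydroxy-2-methoxy-3-(3-methylbut-2-enyl)phenyl]-3-[4-(methoxymethoxy)phenyl]propane-1,3-dione
Product: 11 1-[4-hydroxy-2-methoxy-3-(3-methylbut-2-enyl)phenyl]-3-[4-(methoxymethoxy)phenyl]propane-1,3-dione
Conditions: Pd(OAc)2 (cat.), PPh3, HCO2Na, DMF, 90 °C
Reagents that add atoms: none
Why: Palladium-catalysed hydrodehalogenation with formate as hydride source (oxidative addition, formate exchange, loss of CO2, C–H reductive elimination); with no hydrogen gas and no heterogeneous surface the trisubstituted olefin should not be reduced, and the diketone and acetal are inert.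

Step 8
Reactants: 11 1-[4-hydroxy-2-methoxy-3-(3-methylbut-2-enyl)phenyl]-3-[4-(methoxymethoxy)phenyl]propane-1,3-dione
Product: 12 1-[4-hydroxy-2-methoxy-3-(3-methylbut-2-enyl)phenyl]-3-(4-hydroxyphenyl)propane-1,3-dione
Conditions: 3 M HCl (aq.), MeOH, rt to 40 °C
Reagents that add atoms: none
Why: Acid-catalysed acetal exchange cleaves the aryl methoxymethyl ether; dilute HCl in methanol near room temperature is the usual way to unmask phenols beside prenyl groups without chroman formation, and the methylated C2' oxygen rules out closure of the diketone to a flavone.

## Compound list

1 | 1-(4-hydroxy-2-methoxyphenyl)ethanone | CC(=O)c1ccc(O)cc1OC | starting material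
2 | 1-(5-bromo-4-hydroxy-2-methoxyphenyl)ethanone | CC(=O)c1cc(Br)c(O)cc1OC | intermediate
3 | 3-chloro-3-methylbut-1-yne | CC(C)(Cl)C#C | starting material
4 | 1-[5-bromo-2-methoxy-4-(2-methylbut-3-yn-2-yloxy)phenyl]ethanone | CC(=O)c1cc(Br)c(OC(C)(C)C#C)cc1OC | intermediate
5 | 1-[5-bromo-2-methoxy-4-(2-methylbut-3-en-2-yloxy)phenyl]ethanone | CC(=O)c1cc(Br)c(OC(C)(C)C=C)cc1OC | intermediate
6 | methyl 4-hydroxybenzoate | COC(=O)c1ccc(O)cc1 | starting material
7 | methyl 4-(methoxymethoxy)benzoate | COCOc1ccc(C(=O)OC)cc1 | intermediate
8 | 1-[5-bromo-2-methoxy-4-(2-methylbut-3-en-2-yloxy)phenyl]-3-[4-(methoxymethoxy)phenyl]propane-1,3-dione | COc1cc(OC(C)(C)C=C)c(Br)cc1C(=O)CC(=O)c1ccc(OCOC)cc1 | intermediate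
9 | 1-[5-bromo-2-methoxy-3-(3-methylbut-2-enyl)-4-oxocyclohexa-1,5-dien-1-yl]-3-[4-(methoxymethoxy)phenyl]propane-1,3-dione (racemic at the sp3 ring carbon) | COC1=C(C(=O)CC(=O)c2ccc(OCOC)cc2)C=C(Br)C(=O)C1CC=C(C)C | intermediate
10 | 1-[5-bromo-4-hydroxy-2-methoxy-3-(3-methylbut-2-enyl)phenyl]-3-[4-(methoxymethoxy)phenyl]propane-1,3-dione | COc1c(C(=O)CC(=O)c2ccc(OCOC)cc2)cc(Br)c(O)c1CC=C(C)C | intermediate
11 | 1-[4-hydroxy-2-methoxy-3-(3-methylbut-2-enyl)phenyl]-3-[4-(methoxymethoxy)phenyl]propane-1,3-dione | COc1c(C(=O)CC(=O)c2ccc(OCOC)cc2)ccc(O)c1CC=C(C)C | intermediate
12 | 1-[4-hydroxy-2-methoxy-3-(3-methylbut-2-enyl)phenyl]-3-(4-hydroxyphenyl)propane-1,3-dione | COc1c(C(=O)CC(=O)c2ccc(O)cc2)ccc(O)c1CC=C(C)C | target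

## Step count and risks

Total steps: 8. Longest linear sequence: 7 (steps 1, 2, 3, 5, 6, 7, 8); step 4 prepares the ring B ester on a side branch.

**Step 6 (key step).**
- Risk: ionisation of the tertiary allyl ether may compete with the concerted shift, because the phenoxide carrying bromine and a para acyl group is a good leaving group; this would lose the five-carbon unit and return the phenol.
- Risk: attack at the brominated carbon followed by loss of bromine, and slow thermal breakdown of the diketone, are further possible losses.
- Fallback: the shift is moved to the robust methyl ketone. Compound 5 is heated in PhNEt2 to give 1-[5-bromo-4-hydroxy-2-methoxy-3-(3-methylbut-2-enyl)phenyl]ethanone F1. The phenol of F1 is protected with MOMCl and iPr2NEt to give 1-[5-bromo-2-methoxy-4-(methoxymethoxy)-3-(3-methylbut-2-enyl)phenyl]ethanone F2. F2 is condensed with 7 (NaH, THF) to give 1-[5-bromo-2-methoxy-4-(methoxymethoxy)-3-(3-methylbut-2-enyl)phenyl]-3-[4-(methoxymethoxy)phenyl]propane-1,3-dione F3. Dilute HCl in methanol removes both acetals of F3 to give 1-[5-bromo-4-hydroxy-2-methoxy-3-(3-methylbut-2-enyl)phenyl]-3-(4-hydroxyphenyl)propane-1,3-dione F4. Palladium-catalysed formate reduction of F4 (Pd(OAc)2, PPh3, HCO2Na) then rejoins the route at 12.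

**Step 7.**
- Risk: oxidative addition into an electron-rich aryl bromide with an ortho phenoxide may be slow, the diketonate may sequester palladium, and a palladium hydride may move the prenyl double bond.
- Fallback: a radical chain reduction replaces the metal-catalysed one. Compound 10 is treated with Bu3SnH and AIBN in toluene at 80 °C. The aryl radical is quenched by the tin hydride faster than it can attack the remote olefin, and 11 is reached directly; no new compound is made, so the entry for this fallback is F0.

**Step 5.**
- Risk: the para-alkoxy ester 7 is a deactivated acyl acceptor, so self-aldol condensation of 5 may compete, and prolonged heating may start the sigmatropic shift early.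
- Fallback: the carbon–carbon bond is made by aldol addition. The lithium enolate of 5 (LiN(SiMe3)2, THF, −78 °C) is added to 4-(methoxymethoxy)benzaldehyde F5 to give racemic 1-[5-bromo-2-methoxy-4-(2-methylbut-3-en-2-yloxy)phenyl]-3-hydroxy-3-[4-(methoxymethoxy)phenyl]propan-1-one F6. Oxidation of F6 with Dess–Martin periodinane (NaHCO3, CH2Cl2) returns to the route at 8.

**Step 2.**
- Risk: alkylation of the hindered ortho-bromophenoxide may be slow and the tertiary chloride 3 may eliminate to the enyne; over-reduction in step 3 is a related risk.
- Fallback: the tertiary allyl ether is made directly, bypassing steps 2 and 3. Compound 2 is treated with tert-butyl 2-methylbut-3-en-2-yl carbonate F7 and Pd(PPh3)4 in THF at 0 °C. The allyl complex formed from F7 with zerovalent palladium is captured by the phenoxide at the more substituted terminus under kinetic control, and the route is rejoined at 5.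

## Further compounds

F1 | step 6 | 1-[5-bromo-4-hydroxy-2-methoxy-3-(3-methylbut-2-enyl)phenyl]ethanone | CC(=O)c1cc(Br)c(O)c(CC=C(C)C)c1OC
F2 | step 6 | 1-[5-bromo-2-methoxy-4-(methoxymethoxy)-3-(3-methylbut-2-enyl)phenyl]ethanone | CC(=O)c1cc(Br)c(OCOC)c(CC=C(C)C)c1OC
F3 | step 6 | 1-[5-bromo-2-methoxy-4-(methoxymethoxy)-3-(3-methylbut-2-enyl)phenyl]-3-[4-(methoxymethoxy)phenyl]propane-1,3-dione | COc1c(C(=O)CC(=O)c2ccc(OCOC)cc2)cc(Br)c(OCOC)c1CC=C(C)C
F4 | step 6 | 1-[5-bromo-4-hydroxy-2-methoxy-3-(3-methylbut-2-enyl)phenyl]-3-(4-hydroxyphenyl)propane-1,3-dione | COc1c(C(=O)CC(=O)c2ccc(O)cc2)cc(Br)c(O)c1CC=C(C)C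
F0 | step 7 | none | none
F5 | step 5 | 4-(methoxymethoxy)benzaldehyde | COCOc1ccc(C=O)cc1
F6 | step 5 | 1-[5-bromo-2-methoxy-4-(2-methylbut-3-en-2-yloxy)phenyl]-3-hydroxy-3-[4-(methoxymethoxy)phenyl]propan-1-one (racemic) | COc1cc(OC(C)(C)C=C)c(Br)cc1C(=O)CC(O)c1ccc(OCOC)cc1
F7 | step 2 | tert-butyl 2-methylbut-3-en-2-yl carbonate | CC(C)(C)OC(=O)OC(C)(C)C=C
A1 | alternative 1 | methyl 4-hydroxy-2-methoxy-3-(3-methylbut-2-enyl)benzoate | COC(=O)c1ccc(O)c(CC=C(C)C)c1OC
A2 | alternative 1 | 1,1-dimethoxy-2-(3-methylbut-2-enyl)-3-(trimethylsilyloxy)buta-1,3-diene | COC(OC)=C(CC=C(C)C)C(=C)O[Si](C)(C)C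
A3 | alternative 1 | methyl propiolate | COC(=O)C#C
A4 | alternative 2 | 3-(4-hydroxyphenyl)-1-[2-methoxy-4-(methoxymethoxy)-3-(3-methylbut-2-enyl)phenyl]propane-1,3-dione | COc1c(C(=O)CC(=O)c2ccc(O)cc2)ccc(OCOC)c1CC=C(C)C
A5 | alternative 2 | S-ethyl 3-[2-methoxy-4-(methoxymethoxy)-3-(3-methylbut-2-enyl)phenyl]-3-oxopropanethioate | CCSC(=O)CC(=O)c1ccc(OCOC)c(CC=C(C)C)c1OC
A6 | alternative 2 | 4-hydroxyphenylboronic acid | OB(O)c1ccc(O)cc1
A7 | alternative 3 | 1-[2-methoxy-4-(methoxymethoxy)-3-(3-methylbut-2-enyl)phenyl]-3-[4-(methoxymethoxy)phenyl]propane-1,3-dione | COc1c(C(=O)CC(=O)c2ccc(OCOC)cc2)ccc(OCOC)c1CC=C(C)C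
A8 | alternative 3 | 1-[2-methoxy-4-(methoxymethoxy)-3-(3-methylbut-2-enyl)phenyl]-3-[4-(methoxymethoxy)phenyl]prop-2-yn-1-one | COc1c(C(=O)C#Cc2ccc(OCOC)cc2)ccc(OCOC)c1CC=C(C)C
A9 | alternative 3 | pyrrolidine | C1CCNC1
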